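**Retrosynthetic overview**
- The usual route (1,3-diketone from a 2'-hydroxyacetophenone, then cyclodehydration) is set aside. Instead the pyranone ring is cut at three bonds at once (C4–C4a, C3–C4, O1–C2) into an o-iodophenol, CO and a terminal alkyne, joined by a Pd carbonylative Sonogashira annulation.
- The o-iodophenol comes from 3,4-dimethoxyphenol by regioselective ortho-iodination.
- The alkyne comes from a 3-arylpropanal by Ohira–Bestmann homologation; the aldehyde comes from 5-bromo-2-methoxyphenol and allyl alcohol by a Heck reaction.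
- Both benzene rings are bought; the pyranone is the only ring formed, and it is formed last. No protecting groups are used.

Assumption: the target has no stereocentre and no stereogenic double bond, so it is achiral and the "single enantiomer" requirement is met by the compound itself. Compounds are numbered in the order of the forward route.

**Step 1**
Reactants: 1 3,4-dimethoxyphenol
Product: 2 2-iodo-4,5-dimethoxyphenol
Conditions: NIS (1.0 equiv), MeCN, −10 °C → rt, dark
Reagents that add atoms: N-iodosuccinimide, O=C1CCC(=O)N1I
Why: Electrophilic aromatic iodination; OH directs ortho, and C6 (also para to the 3-OMe, unhindered) reacts far faster than C2, which is squeezed between OH and OMe; no stereocentre is formed.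

**Step 2**
Reactants: 3 5-bromo-2-methoxyphenol; 4 allyl alcohol
Product: 6 3-(3-hydroxy-4-methoxyphenyl)propanal, via enol 5 (not isolated)
Conditions: Pd(OAc)2 (3 mol %), n-Bu4NCl (1 equiv), NaHCO3 (2.5 equiv), DMF, 90 °C
Reagents that add atoms: none
Why: Mizoroki–Heck reaction under Jeffery conditions; aryl-Pd adds to the terminal alkene carbon, β-hydride elimination toward the carbinol gives enol 5, which tautomerises to the aldehyde, and the weak base leaves the free phenol alone; no stereocentre is formed.

**Step 3**
Reactants: 6 3-(3-hydroxy-4-methoxyphenyl)propanal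
Product: 7 5-(but-3-yn-1-yl)-2-methoxyphenol
Conditions: Ohira–Bestmann reagent (1.3 equiv), K2CO3 (3 equiv), MeOH, 0 °C → rt; aq. NH4Cl work-up
Reagents that add atoms: dimethyl (1-diazo-2-oxopropyl)phosphonate (Ohira–Bestmann reagent), CC(=O)C(=[N+]=[N-])P(=O)(OC)OC
Why: Seyferth–Gilbert homologation in the Ohira–Bestmann variant; methanolysis releases dimethyl (diazomethyl)phosphonate, which olefinates the aldehyde, loses N2 and undergoes 1,2-H shift to the terminal alkyne; the mild carbonate conditions suit enolisable aldehydes, and the extra base covers the phenol.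

**Step 4**
Reactants: 2 2-iodo-4,5-dimethoxyphenol; 7 5-(but-3-yn-1-yl)-2-methoxyphenol
Product: 10 2-[2-(3-hydroxy-4-methoxyphenyl)ethyl]-6,7-dimethoxy-4H-chromen-4-one, via alkynone 8 (not isolated), via enaminone 9 (not isolated)
Conditions: PdCl2(dppf) (5 mol %), CO (20 bar), Et2NH (solvent), 120 °C, autoclave; dilute HCl work-up
Reagents that add atoms: carbon monoxide, [C-]#[O+]
Why: Pd-catalysed carbonylative Sonogashira annulation; the electron-rich aryl-Pd inserts CO quickly and the acyl-Pd is alkynylated to alkynone 8, Et2NH adds to give enaminone 9, and the ortho-phenol displaces the amine by addition–elimination, which forces 6-endo closure to the chromone and excludes the 5-exo aurone; the isovanillyl OH is no more nucleophilic than the OH of 2, which the reaction already tolerates, and no stereocentre is formed.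

**Compound list**
1 | 3,4-dimethoxyphenol | COc1ccc(O)cc1OC | starting material
2 | 2-iodo-4,5-dimethoxyphenol | COc1cc(O)c(I)cc1OC | intermediate
3 | 5-bromo-2-methoxyphenol | COc1ccc(Br)cc1O | starting material
4 | allyl alcohol (prop-2-en-1-ol) | C=CCO | starting material
5 | (E)-3-(3-hydroxy-4-methoxyphenyl)prop-1-en-1-ol (enol; not isolated) | COc1ccc(C/C=C/O)cc1O | intermediate
6 | 3-(3-hydroxy-4-methoxyphenyl)propanal | COc1ccc(CCC=O)cc1O | intermediate
7 | 5-(but-3-yn-1-yl)-2-methoxyphenol | COc1ccc(CCC#C)cc1O | intermediate
8 | 1-(2-hydroxy-4,5-dimethoxyphenyl)-5-(3-hydroxy-4-methoxyphenyl)pent-2-yn-1-one (alkynone; not isolated) | COc1ccc(CCC#CC(=O)c2cc(OC)c(OC)cc2O)cc1O | intermediate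
9 | (E)-3-(diethylamino)-1-(2-hydroxy-4,5-dimethoxyphenyl)-5-(3-hydroxy-4-methoxyphenyl)pent-2-en-1-one (enaminone; not isolated) | CCN(CC)/C(CCc1ccc(OC)c(O)c1)=C/C(=O)c1cc(OC)c(OC)cc1O | intermediate
10 | 2-[2-(3-hydroxy-4-methoxyphenyl)ethyl]-6,7-dimethoxy-4H-chromen-4-one | COc1ccc(CCc2cc(=O)c3cc(OC)c(OC)cc3o2)cc1O | target

**Step count and risk**
Total steps: 4. Longest linear sequence: 3 (3 → 6 → 7 → 10); step 1 is a one-step side branch that joins at step 4.

The three steps most likely to fail:

Step 4 (carbonylative annulation). The risks are direct, CO-free Sonogashira coupling leading to a benzofuran, aminocarbonylation of 2 by Et2NH, and acylation of the free phenol of 7. The fallback sets out from 7 and comes back at 8, replacing the Pd/CO chemistry with a polar acetylide addition. Compound 7 is treated with n-BuLi (2.1 equiv, THF, −78 °C) to give the lithium phenoxide/acetylide. This is added to the sodium salt of commercial 2-hydroxy-4,5-dimethoxybenzaldehyde (NaH, THF) and warmed to 0 °C, and aqueous NH4Cl work-up gives racemic 1-(2-hydroxy-4,5-dimethoxyphenyl)-5-(3-hydroxy-4-methoxyphenyl)pent-2-yn-1-ol F1. Activated MnO2 in CH2Cl2 at rt oxidises the benzylic/propargylic alcohol to alkynone 8. Compound 8 is now isolated and closed to 10 through 9 by brief warming with Et2NH in EtOH, which is the second half of step 4.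

Step 2 (Heck reaction with allyl alcohol). The risks are a sluggish, electron-rich aryl bromide, the branched 2-arylpropanal and cinnamyl alcohol by-products, and aldol loss of the product. The fallback sets out from 3 and comes back at 6, using a B-alkyl Suzuki–Miyaura coupling instead. Commercial acrolein diethyl acetal is hydroborated with 9-BBN-H (THF, 0 °C → rt) to give 9-(3,3-diethoxypropyl)-9-borabicyclo[3.3.1]nonane F2. This is coupled in the same pot with 3 (PdCl2(dppf) 3 mol %, aq. K3PO4 3 equiv, THF/DMF, 60 °C) to give 5-(3,3-diethoxypropyl)-2-methoxyphenol F3. Hydrolysis of the acetal with 1 M HCl in THF at rt gives 6.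

Step 3 (Ohira–Bestmann homologation). The risk is aldol self-condensation of the enolisable phenolic aldehyde under K2CO3/MeOH before the diazophosphonate traps it. The fallback sets out from 3 and comes back at 7, bypassing the aldehyde by an sp2–sp3 Negishi coupling. Zinc dust with LiCl in THF at 40 °C inserts into commercial (4-bromobut-1-yn-1-yl)trimethylsilane to give [4-(trimethylsilyl)but-3-yn-1-yl]zinc bromide F4. This is coupled with the sodium phenoxide of 3 (NaH 1 equiv; Pd(OAc)2 2 mol %, SPhos 4 mol %, THF, rt) to give 2-methoxy-5-[4-(trimethylsilyl)but-3-yn-1-yl]phenol F5. Desilylation with K2CO3 in MeOH at rt gives 7.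

**Further compounds**
F1 | step 4 | 1-(2-hydroxy-4,5-dimethoxyphenyl)-5-(3-hydroxy-4-methoxyphenyl)pent-2-yn-1-ol (racemic) | COc1ccc(CCC#CC(O)c2cc(OC)c(OC)cc2O)cc1O
F2 | step 2 | 9-(3,3-diethoxypropyl)-9-borabicyclo[3.3.1]nonane | CCOC(CCB1C2CCCC1CCC2)OCC
F3 | step 2 | 5-(3,3-diethoxypropyl)-2-methoxyphenol | CCOC(CCc1ccc(OC)c(O)c1)OCC
F4 | step 3 | [4-(trimethylsilyl)but-3-yn-1-yl]zinc bromide | C[Si](C)(C)C#CCC[Zn]Br
F5 | step 3 | 2-methoxy-5-[4-(trimethylsilyl)but-3-yn-1-yl]phenol | COc1ccc(CCC#C[Si](C)(C)C)cc1O
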